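**Plan**

- Retrosynthesis: the three O–Si bonds are cut first, then the C3–C7 bond (benzylation of a lactone enolate), then the O1–C5 bond of the oxolan-2-one ring.
- Enabling feature: without its benzyl group, C4 of the lactone lies between two CH2 groups (C3 and C5). The ring is therefore the oxygen-insertion product of a 3-substituted cyclobutanone; shifting one α-CH2 to oxygen makes O1–C5 and turns C4 into a stereocenter.
- The cyclobutanone is masked as a methylidenecyclobutane, and its C7'–aryl bond is cut to an aryl Grignard reagent and 3-methylidenecyclobutane-1-carbonitrile.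
- Forward order: aryl ketone, C7' carbinol, unmasking of the four-membered ketone, ring enlargement to the lactone (the only ring formed), benzyl side chain, desilylation.
- Stereochemistry: C7' (S) from a Corey–Bakshi–Shibata reduction; C4 (R) from the ligand-controlled Baeyer–Villiger step; C3 (R) from alkylation anti to the C4 substituent.

Key step: step 6

Assumption: the antipode of the N,N'-dioxide ligand that gives the 4R lactone in step 6 is identified in a small test run; both antipodes are accessible from the two enantiomers of pipecolic acid.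

**Route**

Step 1
Reactants: 1 4-bromo-2-methoxyphenol
Product: 2 (4-bromo-2-methoxyphenoxy)(tert-butyl)dimethylsilane
Conditions: TBSCl, imidazole, DMF, rt
Reagents that add atoms: tert-butyldimethylsilyl chloride (TBSCl), CC(C)(C)[Si](C)(C)Cl
Why: Imidazole-promoted silylation of a phenol should be fast and clean and gives a protecting group that survives Grignard formation, peracid and amide bases and leaves with fluoride.

Step 2
Reactants: 2 (4-bromo-2-methoxyphenoxy)(tert-butyl)dimethylsilane; 3 3-methylidenecyclobutane-1-carbonitrile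
Product: 6 [4-(tert-butyldimethylsilyloxy)-3-methoxyphenyl](3-methylidenecyclobutyl)methanone, via aryl Grignard reagent 4 (not isolated), via bromomagnesium ketimide 5 (not isolated)
Conditions: Mg turnings, THF, 50 °C; then 3, CuBr·SMe2 (3 mol%), THF, 60 °C; then 1 M aq. HCl, 0 °C
Reagents that add atoms: magnesium, [Mg] (stays only in 4 and 5); water, O (ketone oxygen)
Why: Copper-catalysed Grignard addition to a nitrile stops at the N-magnesio ketimide, which cannot take up a second aryl group and should hydrolyse to the ketone in cold dilute acid without harm to the aryl silyl ether or the exocyclic alkene.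

Step 3
Reactants: 6 [4-(tert-butyldimethylsilyloxy)-3-methoxyphenyl](3-methylidenecyclobutyl)methanone
Product: 8 (S)-[4-(tert-butyldimethylsilyloxy)-3-methoxyphenyl](3-methylidenecyclobutyl)methanol, via catecholboryl ether 7 (not isolated)
Conditions: (R)-2-methyl-CBS-oxazaborolidine [(3aR)-1-methyl-3,3-diphenyltetrahydro-1H,3H-pyrrolo[1,2-c][1,3,2]oxazaborole] (20 mol%), catecholborane (1.8 equiv), toluene, −78 °C; then pH 7 buffer
Reagents that add atoms: catecholborane, B1Oc2ccccc2O1 (boron and its oxygens stay only in 7; the product gains hydrogen only)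
Why: Corey–Bakshi–Shibata reduction with the aryl ring as the large group and the cyclobutyl as the small one should give the (S)-carbinol with the (R)-catalyst, the sense known for aryl alkyl ketones, and catecholborane at −78 °C should not hydroborate the 1,1-disubstituted alkene.

Step 4
Reactants: 8 (S)-[4-(tert-butyldimethylsilyloxy)-3-methoxyphenyl](3-methylidenecyclobutyl)methanol
Product: 9 tert-butyl{4-[(S)-(tert-butyldimethylsilyloxy)(3-methylidenecyclobutyl)methyl]-2-methoxyphenoxy}dimethylsilane
Conditions: TBSCl, imidazole, DMAP (cat.), DMF, 40 °C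
Reagents that add atoms: tert-butyldimethylsilyl chloride (TBSCl), CC(C)(C)[Si](C)(C)Cl
Why: Silylation of the secondary benzylic alcohol under basic conditions avoids ionisation at C7' and masks the hydroxyl for the oxidation and enolate steps.

Step 5
Reactants: 9 tert-butyl{4-[(S)-(tert-butyldimethylsilyloxy)(3-methylidenecyclobutyl)methyl]-2-methoxyphenoxy}dimethylsilane
Product: 11 3-{(S)-(tert-butyldimethylsilyloxy)[4-(tert-butyldimethylsilyloxy)-3-methoxyphenyl]methyl}cyclobutan-1-one, via vicinal diol 10 (not isolated)
Conditions: K2OsO4·2H2O (2 mol%), NaIO4 (4 equiv), 2,6-lutidine (2 equiv), dioxane/H2O 3:1, rt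
Reagents that add atoms: sodium periodate, [Na+].[O-]I(=O)(=O)=O; water, O
Why: Lemieux–Johnson oxidation (catalytic dihydroxylation, then periodate glycol cleavage in the same flask) should unmask the cyclobutanone under near-neutral conditions that spare both silyl ethers and the electron-rich arene.

Step 6
Reactants: 11 3-{(S)-(tert-butyldimethylsilyloxy)[4-(tert-butyldimethylsilyloxy)-3-methoxyphenyl]methyl}cyclobutan-1-one
Product: 13 (4R)-4-{(S)-(tert-butyldimethylsilyloxy)[4-(tert-butyldimethylsilyloxy)-3-methoxyphenyl]methyl}oxolan-2-one, via Criegee adduct 12 (not isolated)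
Conditions: Sc(OTf)3 (5 mol%), N,N'-dioxide ligand 1,1'-(propane-1,3-diyl)bis{(2S)-2-[(2,6-diisopropylphenyl)carbamoyl]piperidine 1-oxide} or its enantiomer (6 mol%), mCPBA (1.3 equiv), EtOAc, −20 °C
Reagents that add atoms: 3-chloroperoxybenzoic acid (mCPBA), OOC(=O)c1cccc(Cl)c1
Why: This is a Baeyer–Villiger oxidation run as a catalytic asymmetric desymmetrization: the scandium-bound cyclobutanone carbonyl takes up the peracid to give Criegee adduct 12, and one α-CH2 then shifts from carbon to the proximal peroxide oxygen with loss of 3-chlorobenzoate, which forms the O1–C5 bond. The closest known reaction type is the chiral Lewis acid catalysed Baeyer–Villiger desymmetrization of prochiral 3-substituted cyclobutanones to β-substituted γ-butyrolactones. The oxolan-2-one ring closes by this 1,2-shift, a ring enlargement of the four-membered ketone by oxygen insertion and not an exo or endo cyclization. The new stereocenter C4 is the former C3 of the cyclobutanone, which becomes stereogenic only because one of its two CH2 arms migrates; the chiral N,N'-dioxide ligand on scandium decides which arm lies antiperiplanar to the O–O bond, and its antipode is chosen for 4R. The step needs group selectivity between two diastereotopic CH2 groups, which the catalyst must supply because the exocyclic C7' center is too remote to bias it, and chemoselectivity for the ketone over the two electron-rich arenes, which the ring strain of the cyclobutanone secures; regioselectivity is no issue because both candidates for migration are CH2. The two possible products are diastereomers, so a minor C4 epimer should be removable by chromatography.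

Step 7
Reactants: 14 vanillin (4-hydroxy-3-methoxybenzaldehyde)
Product: 15 4-(tert-butyldimethylsilyloxy)-3-methoxybenzaldehyde
Conditions: TBSCl, imidazole, DMF, rt
Reagents that add atoms: tert-butyldimethylsilyl chloride (TBSCl), CC(C)(C)[Si](C)(C)Cl
Why: Imidazole-promoted phenol silylation, as in step 1.

Step 8
Reactants: 15 4-(tert-butyldimethylsilyloxy)-3-methoxybenzaldehyde
Product: 16 [4-(tert-butyldimethylsilyloxy)-3-methoxyphenyl]methanol
Conditions: NaBH4, THF/MeOH 10:1, 0 °C
Reagents that add atoms: none
Why: Borohydride reduction of an aryl aldehyde is fast at 0 °C, and the short contact time in a mostly aprotic medium should keep the aryl silyl ether intact.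

Step 9
Reactants: 16 [4-(tert-butyldimethylsilyloxy)-3-methoxyphenyl]methanol
Product: 17 [4-(bromomethyl)-2-methoxyphenoxy](tert-butyl)dimethylsilane
Conditions: CBr4, PPh3, CH2Cl2, 0 °C; used at once
Reagents that add atoms: carbon tetrabromide, BrC(Br)(Br)Br
Why: The Appel reaction converts the benzylic alcohol into the bromide under neutral conditions that a silyl ether tolerates.

Step 10
Reactants: 13 (4R)-4-{(S)-(tert-butyldimethylsilyloxy)[4-(tert-butyldimethylsilyloxy)-3-methoxyphenyl]methyl}oxolan-2-one; 17 [4-(bromomethyl)-2-methoxyphenoxy](tert-butyl)dimethylsilane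
Product: 19 (3R,4R)-4-{(S)-(tert-butyldimethylsilyloxy)[4-(tert-butyldimethylsilyloxy)-3-methoxyphenyl]methyl}-3-[4-(tert-butyldimethylsilyloxy)-3-methoxybenzyl]oxolan-2-one, via lithium enolate 18 (not isolated)
Conditions: LiN(SiMe3)2 (1.1 equiv), THF, −78 °C; then 17 (1.2 equiv), DMPU, −78 to −30 °C
Reagents that add atoms: lithium bis(trimethylsilyl)amide, [Li]N([Si](C)(C)C)[Si](C)(C)C (lithium stays only in 18)
Why: Alkylation of a γ-butyrolactone lithium enolate with a reactive benzylic bromide should take place on the enolate face anti to the bulky C4 substituent, which sets C3 as R and trans to C4, the usual outcome for β-substituted butyrolactones.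

Step 11
Reactants: 19 (3R,4R)-4-{(S)-(tert-butyldimethylsilyloxy)[4-(tert-butyldimethylsilyloxy)-3-methoxyphenyl]methyl}-3-[4-(tert-butyldimethylsilyloxy)-3-methoxybenzyl]oxolan-2-one
Product: 20 (3R,4R)-4-[(S)-hydroxy(4-hydroxy-3-methoxyphenyl)methyl]-3-(4-hydroxy-3-methoxybenzyl)oxolan-2-one
Conditions: Bu4NF (4 equiv), AcOH (4 equiv), THF, 0 °C to rt
Reagents that add atoms: none
Why: Fluoride-mediated desilylation buffered with acetic acid should free both phenols and the benzylic alcohol while keeping the medium near neutral, so that the lactone, the C3 center and the p-hydroxybenzylic alcohol are not disturbed.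

**Compound list**

1 | 4-bromo-2-methoxyphenol | COc1cc(Br)ccc1O | starting material
2 | (4-bromo-2-methoxyphenoxy)(tert-butyl)dimethylsilane | COc1cc(Br)ccc1O[Si](C)(C)C(C)(C)C | intermediate
3 | 3-methylidenecyclobutane-1-carbonitrile | C=C1CC(C#N)C1 | starting material
4 | [4-(tert-butyldimethylsilyloxy)-3-methoxyphenyl]magnesium bromide | COc1cc([Mg]Br)ccc1O[Si](C)(C)C(C)(C)C | intermediate
5 | bromomagnesium salt of [4-(tert-butyldimethylsilyloxy)-3-methoxyphenyl](3-methylidenecyclobutyl)methanimine | C=C1CC(C1)C(=N[Mg]Br)c1ccc(O[Si](C)(C)C(C)(C)C)c(OC)c1 | intermediate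
6 | [4-(tert-butyldimethylsilyloxy)-3-methoxyphenyl](3-methylidenecyclobutyl)methanone | C=C1CC(C1)C(=O)c1ccc(O[Si](C)(C)C(C)(C)C)c(OC)c1 | intermediate
7 | 2-{(S)-[4-(tert-butyldimethylsilyloxy)-3-methoxyphenyl](3-methylidenecyclobutyl)methoxy}-1,3,2-benzodioxaborole | C=C1CC(C1)[C@H](OB1Oc2ccccc2O1)c1ccc(O[Si](C)(C)C(C)(C)C)c(OC)c1 | intermediate
8 | (S)-[4-(tert-butyldimethylsilyloxy)-3-methoxyphenyl](3-methylidenecyclobutyl)methanol | C=C1CC(C1)[C@H](O)c1ccc(O[Si](C)(C)C(C)(C)C)c(OC)c1 | intermediate
9 | tert-butyl{4-[(S)-(tert-butyldimethylsilyloxy)(3-methylidenecyclobutyl)methyl]-2-methoxyphenoxy}dimethylsilane | C=C1CC(C1)[C@H](O[Si](C)(C)C(C)(C)C)c1ccc(O[Si](C)(C)C(C)(C)C)c(OC)c1 | intermediate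
10 | 3-{(S)-(tert-butyldimethylsilyloxy)[4-(tert-butyldimethylsilyloxy)-3-methoxyphenyl]methyl}-1-(hydroxymethyl)cyclobutan-1-ol (cis/trans mixture on the ring) | OCC1(O)CC(C1)[C@H](O[Si](C)(C)C(C)(C)C)c1ccc(O[Si](C)(C)C(C)(C)C)c(OC)c1 | intermediate
11 | 3-{(S)-(tert-butyldimethylsilyloxy)[4-(tert-butyldimethylsilyloxy)-3-methoxyphenyl]methyl}cyclobutan-1-one | O=C1CC(C1)[C@H](O[Si](C)(C)C(C)(C)C)c1ccc(O[Si](C)(C)C(C)(C)C)c(OC)c1 | intermediate
12 | 1-hydroxy-3-{(S)-(tert-butyldimethylsilyloxy)[4-(tert-butyldimethylsilyloxy)-3-methoxyphenyl]methyl}cyclobutyl 3-chlorobenzoperoxoate (Criegee adduct) | OC1(OOC(=O)c2cccc(Cl)c2)CC(C1)[C@H](O[Si](C)(C)C(C)(C)C)c1ccc(O[Si](C)(C)C(C)(C)C)c(OC)c1 | intermediate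
13 | (4R)-4-{(S)-(tert-butyldimethylsilyloxy)[4-(tert-butyldimethylsilyloxy)-3-methoxyphenyl]methyl}oxolan-2-one | O=C1C[C@H](CO1)[C@H](O[Si](C)(C)C(C)(C)C)c1ccc(O[Si](C)(C)C(C)(C)C)c(OC)c1 | intermediate
14 | vanillin (4-hydroxy-3-methoxybenzaldehyde) | COc1cc(C=O)ccc1O | starting material
15 | 4-(tert-butyldimethylsilyloxy)-3-methoxybenzaldehyde | COc1cc(C=O)ccc1O[Si](C)(C)C(C)(C)C | intermediate
16 | [4-(tert-butyldimethylsilyloxy)-3-methoxyphenyl]methanol | COc1cc(CO)ccc1O[Si](C)(C)C(C)(C)C | intermediate
17 | [4-(bromomethyl)-2-methoxyphenoxy](tert-butyl)dimethylsilane | COc1cc(CBr)ccc1O[Si](C)(C)C(C)(C)C | intermediate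
18 | lithium enolate of 13 | [Li]OC1=C[C@H](CO1)[C@H](O[Si](C)(C)C(C)(C)C)c1ccc(O[Si](C)(C)C(C)(C)C)c(OC)c1 | intermediate
19 | (3R,4R)-4-{(S)-(tert-butyldimethylsilyloxy)[4-(tert-butyldimethylsilyloxy)-3-methoxyphenyl]methyl}-3-[4-(tert-butyldimethylsilyloxy)-3-methoxybenzyl]oxolan-2-one | COc1cc(C[C@H]2C(=O)OC[C@@H]2[C@H](O[Si](C)(C)C(C)(C)C)c2ccc(O[Si](C)(C)C(C)(C)C)c(OC)c2)ccc1O[Si](C)(C)C(C)(C)C | intermediate
20 | (3R,4R)-4-[(S)-hydroxy(4-hydroxy-3-methoxyphenyl)methyl]-3-(4-hydroxy-3-methoxybenzyl)oxolan-2-one | COc1cc(C[C@H]2C(=O)OC[C@@H]2[C@H](O)c2ccc(O)c(OC)c2)ccc1O | target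

**Step count**

Total step count: 11. Longest linear sequence: 8 steps (steps 1 to 6, then 10 and 11); steps 7 to 9 make the benzyl bromide in a side branch.

**Steps most likely to fail**

Step 6. The ligand may not discriminate well enough between the two diastereotopic CH2 arms when the bulky silyloxy(aryl)methyl group sits at C3, and the Lewis acid may start ionisation at the benzylic silyl ether. The fallback sets out from cyclobutanone 11 and comes back at lactone 13. Ketone 11 would be deprotonated group-selectively with a chiral lithium amide (lithium bis[(R)-1-phenylethyl]amide or its antipode, chosen for the 4R series) in THF at −100 °C with Me3SiCl present, to give the trimethylsilyl enol ether F1. Ozonolysis (O3, CH2Cl2/MeOH, −78 °C) would cleave the enol ether double bond to the aldehyde acid F2, which is reduced in the same flask with NaBH4 to the hydroxy acid F3. Mild acidification would close F3 to lactone 13.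

Step 3. The catalyst may distinguish the aryl and cyclobutyl groups less well than aryl and methyl, and the alkene may be slowly hydroborated if the reduction has to be warmed. The fallback sets out from ketone 6 and comes back at alcohol 8. Ketone 6 would be reduced with NaBH4 to the racemic [4-(tert-butyldimethylsilyloxy)-3-methoxyphenyl](3-methylidenecyclobutyl)methanol F4. An acylative kinetic resolution would follow, with 2-phenyl-2,3-dihydrobenzo[d]imidazo[2,1-b]thiazole (benzotetramisole, the antipode that acylates the R alcohol), isobutyric anhydride and iPr2NEt in CHCl3 at 0 °C. It would convert the unwanted enantiomer into the (R)-isobutyrate F5 and leave the (S)-alcohol 8, which is separated by chromatography.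

Step 11. Once the phenoxide and the C7' alkoxide are both free, the lactone may migrate to the C7' oxygen, C3 may epimerise, or the benzylic oxygen may be lost through a quinone methide. The fallback sets out from 19 and comes back at target 20, and removes the silyl groups in two stages. KHF2 in MeOH at rt would cleave only the two aryl silyl ethers and give the 7'-O-silyl bisphenol (3R,4R)-4-[(S)-(tert-butyldimethylsilyloxy)(4-hydroxy-3-methoxyphenyl)methyl]-3-(4-hydroxy-3-methoxybenzyl)oxolan-2-one F6. The remaining secondary silyl ether would then be removed with HF·pyridine in pyridine/THF at 0 °C, conditions in which no phenoxide is present, to give 20.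

**Further compounds**

F1 | step 6 | tert-butyl{4-[(S)-(tert-butyldimethylsilyloxy)(3-trimethylsilyloxycyclobut-2-en-1-yl)methyl]-2-methoxyphenoxy}dimethylsilane (ring center set for the 4R series) | C[Si](C)(C)OC1=C[C@@H](C1)[C@H](O[Si](C)(C)C(C)(C)C)c1ccc(O[Si](C)(C)C(C)(C)C)c(OC)c1
F2 | step 6 | (3S,4S)-4-(tert-butyldimethylsilyloxy)-4-[4-(tert-butyldimethylsilyloxy)-3-methoxyphenyl]-3-formylbutanoic acid | OC(=O)C[C@H](C=O)[C@H](O[Si](C)(C)C(C)(C)C)c1ccc(O[Si](C)(C)C(C)(C)C)c(OC)c1
F3 | step 6 | (3R,4S)-4-(tert-butyldimethylsilyloxy)-4-[4-(tert-butyldimethylsilyloxy)-3-methoxyphenyl]-3-(hydroxymethyl)butanoic acid | OC(=O)C[C@H](CO)[C@H](O[Si](C)(C)C(C)(C)C)c1ccc(O[Si](C)(C)C(C)(C)C)c(OC)c1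
F4 | step 3 | racemic [4-(tert-butyldimethylsilyloxy)-3-methoxyphenyl](3-methylidenecyclobutyl)methanol | C=C1CC(C1)C(O)c1ccc(O[Si](C)(C)C(C)(C)C)c(OC)c1
F5 | step 3 | (R)-[4-(tert-butyldimethylsilyloxy)-3-methoxyphenyl](3-methylidenecyclobutyl)methyl 2-methylpropanoate | C=C1CC(C1)[C@@H](OC(=O)C(C)C)c1ccc(O[Si](C)(C)C(C)(C)C)c(OC)c1
F6 | step 11 | (3R,4R)-4-[(S)-(tert-butyldimethylsilyloxy)(4-hydroxy-3-methoxyphenyl)methyl]-3-(4-hydroxy-3-methoxybenzyl)oxolan-2-one | COc1cc(C[C@H]2C(=O)OC[C@@H]2[C@H](O[Si](C)(C)C(C)(C)C)c2ccc(O)c(OC)c2)ccc1O
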